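Feature: in ring C the ketone carbon C4 sits on ring A ortho to O1, and C2 carries only H, ring B and the CH2 group C3. The C3–C4 and C2–H bonds therefore equal the formyl C–H bond of a ring A salicylaldehyde added across a 1-arylvinyl group on O1.
Cuts, in retrosynthetic order: the two MOM–O bonds (O7, O4'); C3–C4 together with C2–H (opens ring C); the C2=C3 methylene (back to an O1 aryl ester); the three aryl–prenyl bonds at C6, C8 and C3'; the O1–C2 acyl bond.
Forward: rings A and B come from simple phenols. An iodinated ring A salicyl alcohol silyl ether and an iodinated ring B acid are joined at O1, and all three prenyl groups enter in one Stille operation. The ester is then methylenated, CH2OTBS is taken to CHO, and ring C closes in the penultimate step.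
Stereochemistry: C2 (S) is the only stereocentre. It is created in the ring closure under control of a chiral bisphosphine on rhodium, and only a mildly acidic step follows, so ring C is not reopened.
Key step: step 11

Remark 1: the sense of induction of DTBM-SEGPHOS on this substrate class is unknown. The route is written with the ligand enantiomer that delivers 2S, which is identified in a trial run.
Remark 2: prenyl = 3-methylbut-2-en-1-yl, MOM = methoxymethyl, TBS = tert-butyldimethylsilyl. Flavanone numbering (O1, C2, C3, C4, C4a, C5–C8, C8a, primed ring B) is used throughout. Compounds 1, 6 and 10 are taken as catalogue items.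

Step 1
Reactants: 1 2,4-dihydroxybenzaldehyde
Product: 2 2,4-dihydroxy-3,5-diiodobenzaldehyde
Conditions: NIS (2.2 equiv), TFA (cat.), MeCN, 0 °C to rt
Reagents that add atoms: N-iodosuccinimide, O=C1CCC(=O)N1I
Why: Electrophilic aromatic iodination; C3 and C5 are the only positions ortho/para to both hydroxyl groups and meta to the formyl group, so two equivalents of NIS should fill exactly these two sites.

Step 2
Reactants: 2 2,4-dihydroxy-3,5-diiodobenzaldehyde
Product: 3 2-hydroxy-3,5-diiodo-4-(methoxymethoxy)benzaldehyde
Conditions: MOMCl (1.1 equiv), K2CO3 (1.2 equiv), acetone, 0 °C to rt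
Reagents that add atoms: chloromethyl methyl ether (MOMCl), COCCl
Why: Williamson-type O-alkylation; the 2-OH is locked in a hydrogen bond to the formyl oxygen while the 4-OH between two iodines is the more acidic one, so one equivalent of the small electrophile should react at O4 only.

Step 3
Reactants: 3 2-hydroxy-3,5-diiodo-4-(methoxymethoxy)benzaldehyde
Product: 4 2-(hydroxymethyl)-4,6-diiodo-5-(methoxymethoxy)phenol
Conditions: NaBH4, THF/MeOH, 0 °C; near-neutral aqueous quench
Reagents that add atoms: none
Why: Borohydride reduction of an aryl aldehyde; aryl iodides and the acetal are inert, and the near-neutral quench avoids ionisation of the electron-rich salicyl alcohol.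

Step 4
Reactants: 4 2-(hydroxymethyl)-4,6-diiodo-5-(methoxymethoxy)phenol
Product: 5 2-{[(tert-butyldimethylsilyl)oxy]methyl}-4,6-diiodo-5-(methoxymethoxy)phenol
Conditions: TBSCl (1.05 equiv), imidazole (2.2 equiv), CH2Cl2, 0 °C
Reagents that add atoms: tert-butyldimethylsilyl chloride, CC(C)(C)[Si](C)(C)Cl
Why: Chemoselective silylation; the unhindered primary benzylic alcohol should react well ahead of a phenol flanked on both sides (iodine and the CH2O arm), as is usual for salicyl alcohols.

Step 5
Reactants: 6 4-hydroxy-3-iodobenzoic acid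
Product: 8 3-iodo-4-(methoxymethoxy)benzoic acid, via methoxymethyl ester 7 (not isolated)
Conditions: MOMCl (2.4 equiv), K2CO3 (3 equiv), DMF, 0 °C to rt; then LiOH, THF/H2O, rt; 1 M HCl to pH 4, 0 °C
Reagents that add atoms: chloromethyl methyl ether (MOMCl), COCCl; lithium hydroxide, [Li+].[OH-] (its oxygen enters the carboxyl group on acyl–oxygen cleavage)
Why: Double O-alkylation followed by saponification; the MOM ester is an acyl acetal that hydroxide cleaves at room temperature, whereas the aryl MOM ether is stable to base and to the brief cold acidification.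

Step 6
Reactants: 5 2-{[(tert-butyldimethylsilyl)oxy]methyl}-4,6-diiodo-5-(methoxymethoxy)phenol; 8 3-iodo-4-(methoxymethoxy)benzoic acid
Product: 9 2-{[(tert-butyldimethylsilyl)oxy]methyl}-4,6-diiodo-5-(methoxymethoxy)phenyl 3-iodo-4-(methoxymethoxy)benzoate
Conditions: DCC (1.2 equiv), DMAP (0.3 equiv), CH2Cl2, 0 °C to rt
Reagents that add atoms: none
Why: Steglich esterification; acyl transfer through DMAP works for hindered acidic phenols and, unlike acid chloride formation, releases no HCl that could attack the MOM ethers.

Step 7
Reactants: 9 the triiodo aryl benzoate from step 6; 10 tributyl(3-methylbut-2-en-1-yl)stannane (3.6 equiv)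
Product: 11 2-{[(tert-butyldimethylsilyl)oxy]methyl}-5-(methoxymethoxy)-4,6-diprenylphenyl 4-(methoxymethoxy)-3-prenylbenzoate
Conditions: Pd(PPh3)4 (10 mol %), DMF (degassed), 90 °C
Reagents that add atoms: none
Why: Threefold Stille coupling; each C–I bond adds to zerovalent palladium, prenyl passes from tin to palladium, reductive elimination at the unsubstituted allyl terminus gives the linear prenyl arene, and the base-free medium spares the aryl ester, silyl ether and acetals.

Step 8
Reactants: 11 the triprenylated aryl benzoate from step 7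
Product: 12 tert-butyl{[4-(methoxymethoxy)-2-({1-[4-(methoxymethoxy)-3-prenylphenyl]ethenyl}oxy)-3,5-diprenylphenyl]methoxy}dimethylsilane
Conditions: Cp2TiMe2 (3 equiv), toluene, 75 °C, dark; basic alumina
Reagents that add atoms: dimethyltitanocene Cp2TiMe2, [CH3-].[CH3-].[Ti+4].c1cc[cH-]c1.c1cc[cH-]c1
Why: Petasis methylenation; Cp2Ti=CH2 formed on heating adds to the only carbonyl group and cycloreverts to the enol ether, aryl benzoates being standard substrates, while trisubstituted olefins, acetals and the silyl ether do not react.

Step 9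
Reactants: 12 the silyl-protected aryl 1-arylvinyl ether from step 8
Product: 13 [4-(methoxymethoxy)-2-({1-[4-(methoxymethoxy)-3-prenylphenyl]ethenyl}oxy)-3,5-diprenylphenyl]methanol
Conditions: TBAF (1.1 equiv), THF, 0 °C; aqueous work-up at pH 7–8
Reagents that add atoms: none
Why: Fluoride desilylation; the medium stays basic, so the acid-labile enol ether and the MOM ethers should be untouched.

Step 10
Reactants: 13 the benzylic alcohol from step 9
Product: 14 4-(methoxymethoxy)-2-({1-[4-(methoxymethoxy)-3-prenylphenyl]ethenyl}oxy)-3,5-diprenylbenzaldehyde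
Conditions: activated MnO2 (15 equiv), CH2Cl2, rt; filtration, Et3N-deactivated silica
Reagents that add atoms: none
Why: MnO2 oxidation of an electron-rich benzylic alcohol; it is neutral and heterogeneous, stops at the aldehyde and attacks neither the enol ether nor the prenyl groups.

Step 11
Reactants: 14 4-(methoxymethoxy)-2-({1-[4-(methoxymethoxy)-3-prenylphenyl]ethenyl}oxy)-3,5-diprenylbenzaldehyde
Product: 15 (2S)-7,4'-bis(methoxymethoxy)-6,8,3'-triprenylflavanone
Conditions: [Rh(cod)Cl]2 (2.5 mol %), DTBM-SEGPHOS (5.5 mol %, the enantiomer that gives 2S), NaB[3,5-(CF3)2C6H3]4 (5 mol %), 2,6-di-tert-butyl-4-methylpyridine (10 mol %), 4 Å MS, 1,4-dioxane, 70 °C, Ar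
Reagents that add atoms: none
Why: Proposed new method: the cationic bisphosphine complex of monovalent rhodium adds oxidatively into the formyl C–H bond of 14, the resulting acyl hydride of trivalent rhodium binds the vinyl ether that O1 keeps within reach of the metal, reversible migratory insertion places hydride on C2 and rhodium on the terminal carbon C3, and C–C reductive elimination from the seven-membered acyl–alkyl rhodacycle makes C3–C4 and releases the catalyst. The closest known reaction type is the enantioselective endo hydroacylation of ortho-(2-substituted allyl)benzaldehydes to 3-substituted tetralones and of 2-(1-arylvinyl)benzaldehydes to 3-arylindanones; 14 is the analogue with O1 in place of the benzylic CH2, and an enol ether has not been shown as the acceptor. Ring C closes in a formal 6-endo-trig mode, both olefin carbons ending up in the ring. C2, the only new stereocentre, is fixed when hydride reaches one enantioface of the bound olefin, and that face is chosen by the quadrant pattern of the bulky atropisomeric ligand, which has to tell the ring B aryl group from the O1 aryloxy arm. Regioselectivity over 5-exo closure rests on the 1,1-disubstitution of the olefin, because rhodium on C2 would be a crowded tertiary alkyl (hemmed in further by the C8 prenyl group next to O1) whose reductive elimination to a quaternary centre is slow, so the reversible insertion should drain through the primary alkyl. Chemoselectivity rests on the prenyl olefins being trisubstituted and none standing ortho to the formyl group, while the non-coordinating borate, the hindered pyridine and the sieves keep acid away from the enol ether and the electron-rich ligand favours reductive elimination over decarbonylation.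

Step 12
Reactants: 15 (2S)-7,4'-bis(methoxymethoxy)-6,8,3'-triprenylflavanone
Product: 16 (2S)-7,4'-dihydroxy-6,8,3'-triprenylflavanone
Conditions: HCl (1.25 M in MeOH), 0 °C to rt, stopped at full conversion; NaHCO3 quench
Reagents that add atoms: none
Why: Acid-catalysed acetal exchange with methanol; aryl MOM ethers of ortho-prenylated flavanones are routinely cleaved this way, the dilute acid and low temperature should leave the prenyl groups uncyclised, and C2 is not epimerised because ring opening of flavanones needs base.

Compound list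
1 | 2,4-dihydroxybenzaldehyde | O=Cc1ccc(O)cc1O | starting material
2 | 2,4-dihydroxy-3,5-diiodobenzaldehyde | O=Cc1cc(I)c(O)c(I)c1O | intermediate
3 | 2-hydroxy-3,5-diiodo-4-(methoxymethoxy)benzaldehyde | O=Cc1cc(I)c(OCOC)c(I)c1O | intermediate
4 | 2-(hydroxymethyl)-4,6-diiodo-5-(methoxymethoxy)phenol | OCc1cc(I)c(OCOC)c(I)c1O | intermediate
5 | 2-{[(tert-butyldimethylsilyl)oxy]methyl}-4,6-diiodo-5-(methoxymethoxy)phenol | CC(C)(C)[Si](C)(C)OCc1cc(I)c(OCOC)c(I)c1O | intermediate
6 | 4-hydroxy-3-iodobenzoic acid | O=C(O)c1ccc(O)c(I)c1 | starting material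
7 | methoxymethyl 3-iodo-4-(methoxymethoxy)benzoate (not isolated) | COCOC(=O)c1ccc(OCOC)c(I)c1 | intermediate
8 | 3-iodo-4-(methoxymethoxy)benzoic acid | O=C(O)c1ccc(OCOC)c(I)c1 | intermediate
9 | 2-{[(tert-butyldimethylsilyl)oxy]methyl}-4,6-diiodo-5-(methoxymethoxy)phenyl 3-iodo-4-(methoxymethoxy)benzoate | CC(C)(C)[Si](C)(C)OCc1cc(I)c(OCOC)c(I)c1OC(=O)c1ccc(OCOC)c(I)c1 | intermediate
10 | tributyl(3-methylbut-2-en-1-yl)stannane | CCCC[Sn](CCCC)(CCCC)CC=C(C)C | starting material
11 | 2-{[(tert-butyldimethylsilyl)oxy]methyl}-5-(methoxymethoxy)-4,6-diprenylphenyl 4-(methoxymethoxy)-3-prenylbenzoate | CC(C)(C)[Si](C)(C)OCc1cc(CC=C(C)C)c(OCOC)c(CC=C(C)C)c1OC(=O)c1ccc(OCOC)c(CC=C(C)C)c1 | intermediate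
12 | tert-butyl{[4-(methoxymethoxy)-2-({1-[4-(methoxymethoxy)-3-prenylphenyl]ethenyl}oxy)-3,5-diprenylphenyl]methoxy}dimethylsilane | CC(C)(C)[Si](C)(C)OCc1cc(CC=C(C)C)c(OCOC)c(CC=C(C)C)c1OC(=C)c1ccc(OCOC)c(CC=C(C)C)c1 | intermediate
13 | [4-(methoxymethoxy)-2-({1-[4-(methoxymethoxy)-3-prenylphenyl]ethenyl}oxy)-3,5-diprenylphenyl]methanol | OCc1cc(CC=C(C)C)c(OCOC)c(CC=C(C)C)c1OC(=C)c1ccc(OCOC)c(CC=C(C)C)c1 | intermediate
14 | 4-(methoxymethoxy)-2-({1-[4-(methoxymethoxy)-3-prenylphenyl]ethenyl}oxy)-3,5-diprenylbenzaldehyde | O=Cc1cc(CC=C(C)C)c(OCOC)c(CC=C(C)C)c1OC(=C)c1ccc(OCOC)c(CC=C(C)C)c1 | intermediate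
15 | (2S)-7-(methoxymethoxy)-2-[4-(methoxymethoxy)-3-prenylphenyl]-6,8-diprenylchroman-4-one | CC(C)=CCc1cc([C@@H]2CC(=O)c3cc(CC=C(C)C)c(OCOC)c(CC=C(C)C)c3O2)ccc1OCOC | intermediate
16 | (2S)-7-hydroxy-2-(4-hydroxy-3-prenylphenyl)-6,8-diprenylchroman-4-one | CC(C)=CCc1cc([C@@H]2CC(=O)c3cc(CC=C(C)C)c(O)c(CC=C(C)C)c3O2)ccc1O | target

Total step count: 12. Longest linear sequence: 11 (steps 1–4 and 6–12).

Steps most likely to fail

1. Step 11. The acyl hydride may decarbonylate before insertion. The oxygen and aryl substituents on C2 may draw rhodium to that carbon and divert the closure into the 5-exo sense. The enol ether may hydrolyse on the Lewis acidic metal, or facial selectivity may be poor.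
The fallback abandons hydroacylation. It builds ring C by oxa-Michael closure of a chalcone and secures the enantiomer by kinetic resolution, all known chemistry. It sets out from 3.
- MeMgBr (2.2 equiv, THF, −78 to 0 °C) should give 1-[2-hydroxy-3,5-diiodo-4-(methoxymethoxy)phenyl]ethanol F1.
- MnO2 should oxidise this to 1-[2-hydroxy-3,5-diiodo-4-(methoxymethoxy)phenyl]ethanone F2.
- Commercial 4-hydroxy-3-iodobenzaldehyde is protected (MOMCl, K2CO3, acetone) as 3-iodo-4-(methoxymethoxy)benzaldehyde F3.
- Claisen–Schmidt condensation of the ketone and the aldehyde (KOH, EtOH, rt) should give (E)-1-[2-hydroxy-3,5-diiodo-4-(methoxymethoxy)phenyl]-3-[3-iodo-4-(methoxymethoxy)phenyl]prop-2-en-1-one F4.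
- NaOAc in refluxing EtOH should close this to racemic 6,8,3'-triiodo-7,4'-bis(methoxymethoxy)flavanone F5.
- Threefold Stille coupling with 10 under the conditions of step 7 should give racemic 7,4'-bis(methoxymethoxy)-6,8,3'-triprenylflavanone F6.
- Asymmetric transfer hydrogenation follows, with whichever antipode of [Cp*RhCl(TsDPEN)] consumes the 2R enantiomer (HCO2H/Et3N, EtOAc, rt), stopped near half conversion. It should reduce that enantiomer to (2R,4R)-7,4'-bis(methoxymethoxy)-6,8,3'-triprenylflavan-4-ol F7 and leave the 2S ketone.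

Chromatography then returns to the route at 15.

2. Step 7. The coupling may stall at the C–I bond flanked by two oxygen substituents. Allyl transposition may occur during transfer from tin. The arylpalladium species next to the acyloxy group may attack the benzoate ring instead of being prenylated.
The fallback prenylates the two fragments before they are joined and uses boron in place of tin, which the absence of the ester allows. It sets out from 5 and 8.
- Suzuki–Miyaura coupling of 5 with prenylboronic acid pinacol ester (Pd(dppf)Cl2, K3PO4, THF/H2O, 70 °C) should give 2-{[(tert-butyldimethylsilyl)oxy]methyl}-5-(methoxymethoxy)-4,6-diprenylphenol F8.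
- The same coupling on the potassium salt of 8 should give 4-(methoxymethoxy)-3-prenylbenzoic acid F9.

Steglich esterification of the two as in step 6 comes back to the route at 11.

3. Step 12. Once a phenol is freed, acid may close it onto the neighbouring prenyl group. Long exposure needed for the second, more hindered acetal may also erode the configuration at C2.
The fallback replaces solvolysis by a two-stage protecting-group exchange without Brønsted acid. It sets out from 15. TMSOTf and 2,2'-bipyridyl (MeCN, 0 °C) should convert both aryl MOM ethers into silyl ethers, giving (2S)-7,4'-bis(trimethylsilyloxy)-6,8,3'-triprenylflavanone F10. Water at neutral pH should then hydrolyse this in the same work-up, coming back to the route at 16.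

Further compounds
F1 | step 11 | 1-[2-hydroxy-3,5-diiodo-4-(methoxymethoxy)phenyl]ethanol (racemic) | CC(O)c1cc(I)c(OCOC)c(I)c1O
F2 | step 11 | 1-[2-hydroxy-3,5-diiodo-4-(methoxymethoxy)phenyl]ethanone | CC(=O)c1cc(I)c(OCOC)c(I)c1O
F3 | step 11 | 3-iodo-4-(methoxymethoxy)benzaldehyde | O=Cc1ccc(OCOC)c(I)c1
F4 | step 11 | (E)-1-[2-hydroxy-3,5-diiodo-4-(methoxymethoxy)phenyl]-3-[3-iodo-4-(methoxymethoxy)phenyl]prop-2-en-1-one | O=C(/C=C/c1ccc(OCOC)c(I)c1)c1cc(I)c(OCOC)c(I)c1O
F5 | step 11 | racemic 6,8,3'-triiodo-7,4'-bis(methoxymethoxy)flavanone | O=C1CC(c2ccc(OCOC)c(I)c2)Oc2c(I)c(OCOC)c(I)cc21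
F6 | step 11 | racemic 7,4'-bis(methoxymethoxy)-6,8,3'-triprenylflavanone | CC(C)=CCc1cc(C2CC(=O)c3cc(CC=C(C)C)c(OCOC)c(CC=C(C)C)c3O2)ccc1OCOC
F7 | step 11 | (2R,4R)-7,4'-bis(methoxymethoxy)-6,8,3'-triprenylflavan-4-ol | CC(C)=CCc1cc([C@H]2C[C@@H](O)c3cc(CC=C(C)C)c(OCOC)c(CC=C(C)C)c3O2)ccc1OCOC
F8 | step 7 | 2-{[(tert-butyldimethylsilyl)oxy]methyl}-5-(methoxymethoxy)-4,6-diprenylphenol | CC(C)(C)[Si](C)(C)OCc1cc(CC=C(C)C)c(OCOC)c(CC=C(C)C)c1O
F9 | step 7 | 4-(methoxymethoxy)-3-prenylbenzoic acid | O=C(O)c1ccc(OCOC)c(CC=C(C)C)c1
F10 | step 12 | (2S)-7,4'-bis(trimethylsilyloxy)-6,8,3'-triprenylflavanone | CC(C)=CCc1cc([C@@H]2CC(=O)c3cc(CC=C(C)C)c(O[Si](C)(C)C)c(CC=C(C)C)c3O2)ccc1O[Si](C)(C)C
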